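**Direct plan and its weak points**

A direct plan would take the intact flavonol galangin A1, methylate its 7-OH and benzylate its 3-OH to give A2, and install the C8 oxygen as the butanoate by an Elbs-type para-oxidation of the 5-phenolate to give A3. It would end by hydrogenolysis of the benzyl ether.
- The C8–O bond formation on the finished core would be the weakest step. C8 must be told apart from the equally activated C6, persulfate-type oxidations of 5-hydroxyflavones are low-yielding, and an acyloxy-transfer version has no precedent.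
- The one-pot 7-O-methylation and 3-O-benzylation of A1 would rest on small acidity differences among three hydroxyls, so over- and mis-alkylated material is expected.
- The design as a whole borrows the skeleton and sorts out the ring A oxygens afterwards, so its steps build no carbon framework.

**Retrosynthetic overview of the new route**

- Ring A is not taken from a phenol. It is built last, onto the C5=C6 edge of a finished 4-pyranone (ring C, already carrying the phenyl ring B and the 3-oxygen).
- The feature used is the masked methoxyhydroquinone of ring A: C5(OH)–C6(H)–C7(OMe)–C8(O-butanoyl), with para oxygens at C5 and C8, fused across C4a–C8a. This is the substitution pattern that the ring expansion of a 4-oxy-cyclobutenone made from methyl semisquarate delivers.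
- Disconnections: C4a–C5 (6π-electrocyclization of a dienylketene) and C8–C8a (addition of the C6-lithiated pyranone to the semisquarate). The attacked carbonyl becomes C8 and is acylated in the same flask; the other carbonyl becomes the free 5-OH.
- Ring order: ring C from furfural by oxidative ring expansion, then ring A. No C–H oxidation at C8, no sorting of phenols, one protecting group.

Key step: step 6

Assumption: methyl semisquarate 10 is taken to behave like the well-studied 3-alkoxycyclobutenediones, which add organolithium reagents at the ketone carbonyl next to the alkoxy-bearing carbon. The target is achiral; all stereocentres of intermediates are racemic and are erased.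

**Route**

Step 1
Reactants: 1 furfural; 2 phenylmagnesium bromide
Product: 3 furan-2-yl(phenyl)methanol (racemic)
Conditions: PhMgBr (1.1 equiv), THF, 0 °C → rt; then sat. aq. NH4Cl
Reagents that add atoms: none
Why: Grignard addition to the aldehyde; the new carbinol centre is racemic and is destroyed in step 2.

Step 2
Reactants: 3 furan-2-yl(phenyl)methanol
Product: 6 3-hydroxy-2-phenyl-4H-pyran-4-one, via hemiacetal enone 4 (not isolated), via chloro enone 5 (not isolated)
Conditions: Cl2 (2.1 equiv), MeCN/H2O, −10 → 0 °C; then 95 °C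
Reagents that add atoms: water, O
Why: Achmatowicz-type oxidative ring expansion of the furyl carbinol, then chlorination of the enone and hydrolytic aromatization in the same pot, the sequence by which maltol-type 2-substituted 3-hydroxy-4-pyranones are made from furfuryl alcohols; the carbinol oxygen becomes the ring oxygen, the furan oxygen becomes the 3-OH, and the stereocentres of 4 and 5 vanish.

Step 3
Reactants: 6 3-hydroxy-2-phenyl-4H-pyran-4-one
Product: 7 3-[(4-methoxybenzyl)oxy]-2-phenyl-4H-pyran-4-one
Conditions: 4-methoxybenzyl chloride (1.1 equiv), K2CO3 (1.5 equiv), KI (cat.), DMF, 60 °C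
Reagents that add atoms: 4-methoxybenzyl chloride, COc1ccc(CCl)cc1
Why: Williamson etherification of the acidic enolic 3-OH, giving an ether that should tolerate a lithium amide at −78 °C and heating to 140 °C and that leaves by neutral hydrogenolysis.

Step 4
Reactants: 8 dimethyl squarate
Product: 10 3-methoxycyclobut-3-ene-1,2-dione (methyl semisquarate), via 4-hydroxy-2,3-dimethoxycyclobut-2-en-1-one 9 (not isolated)
Conditions: LiAlH(Ot-Bu)3 (1.05 equiv), THF, −78 °C; then 6 M aq. HCl, CH2Cl2, 0 °C → rt
Reagents that add atoms: water, O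
Why: Mono-reduction of one vinylogous ester carbonyl by the bulky hydride, then acid-mediated allylic transposition with loss of methanol, the established entry to 3-alkoxycyclobutenediones from dialkyl squarates; water supplies the new carbonyl oxygen.

Step 5
Reactants: 7 3-[(4-methoxybenzyl)oxy]-2-phenyl-4H-pyran-4-one; 10 methyl semisquarate
Product: 13 1-{5-[(4-methoxybenzyl)oxy]-4-oxo-6-phenyl-4H-pyran-2-yl}-2-methoxy-4-oxocyclobut-2-en-1-yl butanoate (racemic), via 6-lithio pyranone 11 (not isolated), via lithium cyclobutenolate 12 (not isolated)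
Conditions: lithium 2,2,6,6-tetramethylpiperidide (from 2,2,6,6-tetramethylpiperidine and n-BuLi, 1.05 equiv), THF, −78 °C, 20 min; cannulated into 10 (1.2 equiv), THF, −78 °C; then butyric anhydride (1.5 equiv), −78 → 0 °C
Reagents that add atoms: butyric anhydride, CCCC(=O)OC(=O)CCC
Why: Deprotonative lithiation of the 4-pyranone at C6, the carbon next to the ring oxygen (as in the C2-lithiation of 3-substituted chromones and 1-alkyl-4-quinolones), then 1,2-addition to the ketone carbonyl of 10 (the other carbonyl is a deactivated vinylogous ester) and O-acylation of the tertiary lithium alkoxide; the new quaternary centre is racemic and is destroyed in step 6.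

Step 6
Reactants: 13 cyclobutenone butanoate
Product: 16 5-hydroxy-7-methoxy-3-[(4-methoxybenzyl)oxy]-4-oxo-2-phenyl-4H-chromen-8-yl butanoate, via dienylketene 14 (not isolated), via 4a-H dienone 15 (not isolated)
Conditions: p-xylene (0.02 M, degassed), 138 °C, argon
Reagents that add atoms: none
Why: Moore–Liebeskind ring expansion: thermal conrotatory 4π ring opening of the cyclobutenone gives dienylketene 14, the butanoyloxy donor rotating outward so that the pyranonyl group lies cis to the ketene; 6π-electrocyclization then joins the ketene carbon to C5 of the pyranone, closing the six-membered ring A through the C4a–C5 bond, and the doubly activated C4a–H of dienone 15 enolizes at once to the chelated 5-OH. The closest known reactions are the thermolyses of 4-aryl-, 4-alkenyl- and 4-heteroaryl-4-oxycyclobutenones (oxygen free, silylated, alkylated or acylated) to hydroquinones and their mono-protected forms, including annulations onto furans, pyridines and uracils. No stereocentre remains, since the quaternary centre of 13 and the C4a centre of 15 are both erased. The step needs torquoselectivity, which the oxygen donor on the ring-opening carbon secures, and regiochemistry, which connectivity fixes because the ketene can reach only the one ring carbon next to the point of attachment. C5-OH, C6-H, C7-OMe and C8-O-butanoyl therefore arrive already differentiated: the 5-OH is born free while the 8-oxygen already carries its ester, so no free hydroquinone is exposed and no selective acylation is needed.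

Step 7
Reactants: 16 5-hydroxy-7-methoxy-3-[(4-methoxybenzyl)oxy]-4-oxo-2-phenyl-4H-chromen-8-yl butanoate
Product: 17 3,5-dihydroxy-7-methoxy-4-oxo-2-phenyl-4H-chromen-8-yl butanoate (target)
Conditions: H2 (1 atm), 10% Pd/C, EtOAc, rt
Reagents that add atoms: none
Why: Catalytic hydrogenolysis of the 4-methoxybenzyl ether, under which the aryl butanoate, the aryl methyl ether and the tetrasubstituted C2=C3 bond should be inert in a non-nucleophilic solvent; the product has no stereocentre.

**Compound list**

1 | furfural (furan-2-carbaldehyde) | O=Cc1ccco1 | starting material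
2 | phenylmagnesium bromide | Br[Mg]c1ccccc1 | starting material
3 | furan-2-yl(phenyl)methanol (racemic) | OC(c1ccco1)c1ccccc1 | intermediate
4 | 6-hydroxy-2-phenyl-2H-pyran-3(6H)-one (diastereomer mixture, racemic) | O=C1C=CC(O)OC1c1ccccc1 | intermediate (not isolated)
5 | 4-chloro-6-hydroxy-2-phenyl-2H-pyran-3(6H)-one (diastereomer mixture, racemic) | O=C1C(Cl)=CC(O)OC1c1ccccc1 | intermediate (not isolated)
6 | 3-hydroxy-2-phenyl-4H-pyran-4-one | O=c1ccoc(-c2ccccc2)c1O | intermediate
7 | 3-[(4-methoxybenzyl)oxy]-2-phenyl-4H-pyran-4-one | COc1ccc(COc2c(-c3ccccc3)occc2=O)cc1 | intermediate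
8 | dimethyl squarate (3,4-dimethoxycyclobut-3-ene-1,2-dione) | COC1=C(OC)C(=O)C1=O | starting material
9 | 4-hydroxy-2,3-dimethoxycyclobut-2-en-1-one (racemic) | COC1=C(OC)C(O)C1=O | intermediate (not isolated)
10 | 3-methoxycyclobut-3-ene-1,2-dione (methyl semisquarate) | COC1=CC(=O)C1=O | intermediate
11 | 6-lithio-3-[(4-methoxybenzyl)oxy]-2-phenyl-4H-pyran-4-one | COc1ccc(COc2c(-c3ccccc3)oc([Li])cc2=O)cc1 | intermediate (not isolated)
12 | lithium 1-{5-[(4-methoxybenzyl)oxy]-4-oxo-6-phenyl-4H-pyran-2-yl}-2-methoxy-4-oxocyclobut-2-en-1-olate (racemic) | [Li+].[O-]C1(C(OC)=CC1=O)c1cc(=O)c(OCc2ccc(OC)cc2)c(-c2ccccc2)o1 | intermediate (not isolated)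
13 | 1-{5-[(4-methoxybenzyl)oxy]-4-oxo-6-phenyl-4H-pyran-2-yl}-2-methoxy-4-oxocyclobut-2-en-1-yl butanoate (racemic) | CCCC(=O)OC1(C(OC)=CC1=O)c1cc(=O)c(OCc2ccc(OC)cc2)c(-c2ccccc2)o1 | intermediate
14 | (Z)-dienylketene: 2-methoxy-1-{5-[(4-methoxybenzyl)oxy]-4-oxo-6-phenyl-4H-pyran-2-yl}-4-oxobuta-1,3-dien-1-yl butanoate, pyranonyl cis to the ketene | O=C=C/C(OC)=C(/OC(=O)CCC)c1cc(=O)c(OCc2ccc(OC)cc2)c(-c2ccccc2)o1 | intermediate (not isolated)
15 | 7-methoxy-3-[(4-methoxybenzyl)oxy]-4,5-dioxo-2-phenyl-4a,5-dihydro-4H-chromen-8-yl butanoate (racemic at C4a) | CCCC(=O)OC1=C2OC(-c3ccccc3)=C(OCc3ccc(OC)cc3)C(=O)C2C(=O)C=C1OC | intermediate (not isolated)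
16 | 5-hydroxy-7-methoxy-3-[(4-methoxybenzyl)oxy]-4-oxo-2-phenyl-4H-chromen-8-yl butanoate | CCCC(=O)Oc1c(OC)cc(O)c2c(=O)c(OCc3ccc(OC)cc3)c(-c3ccccc3)oc12 | intermediate
17 | 3,5-dihydroxy-7-methoxy-4-oxo-2-phenyl-4H-chromen-8-yl butanoate (achiral) | CCCC(=O)Oc1c(OC)cc(O)c2c(=O)c(O)c(-c3ccccc3)oc12 | target

**Step count and risks**

Total steps: 7. Longest linear sequence: 6 (steps 1, 2, 3, 5, 6, 7); step 4 is a one-step branch.

Steps most likely to fail:

1. Step 5. The amide base could remove the C5 proton next to the carbonyl instead of the C6 proton, the lithiated pyranone could add to unmetalated 7, or it could attack 10 in a conjugate manner. The fallback sets out from 7. Zincation with TMPZnCl·LiCl in the presence of MgCl2 (THF, 25 °C), where the carbonyl-bound Lewis acid is expected to steer chromone-type zincation to the carbon next to the ring oxygen, would give {5-[(4-methoxybenzyl)oxy]-4-oxo-6-phenyl-4H-pyran-2-yl}zinc chloride F1. Iodolysis with I2 would give 6-iodo-3-[(4-methoxybenzyl)oxy]-2-phenyl-4H-pyran-4-one F2, an isolable compound on which the site of metalation can be checked. Iodine–magnesium exchange (i-PrMgCl·LiCl, THF, −40 °C) would give {5-[(4-methoxybenzyl)oxy]-4-oxo-6-phenyl-4H-pyran-2-yl}magnesium chloride F3, far less basic than 11. Its addition to 10 would give chloromagnesium 1-{5-[(4-methoxybenzyl)oxy]-4-oxo-6-phenyl-4H-pyran-2-yl}-2-methoxy-4-oxocyclobut-2-en-1-olate F4, and a butyric anhydride quench comes back to the route at 13.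

2. Step 6. The butanoyloxy group could rotate inward or transfer its acyl group to the ketene, or ring opening of the ester could be slow enough for decomposition to compete. The fallback sets out from 12, generated as in step 5. Quenching with aq. NH4Cl in place of the anhydride would give 6-(1-hydroxy-2-methoxy-4-oxocyclobut-2-en-1-yl)-3-[(4-methoxybenzyl)oxy]-2-phenyl-4H-pyran-4-one F5. Its thermolysis (toluene, 110 °C, argon), with the free hydroxyl as the strongest outward-rotating donor, would give 5,8-dihydroxy-7-methoxy-3-[(4-methoxybenzyl)oxy]-2-phenyl-4H-chromen-4-one F6. Butanoyl chloride (1.05 equiv, pyridine, CH2Cl2, 0 °C) should acylate only the non-chelated 8-OH, which comes back to the route at 16.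

3. Step 2. The one-pot chlorine oxidation could over-halogenate, polymerize the furan, or stall at the hydrolysis stage. The fallback sets out from 3. Achmatowicz oxidation with NBS (NaHCO3, THF/H2O, 0 °C) would give 4, now isolated. Acetalization (HC(OMe)3, BF3·OEt2 cat., CH2Cl2) would give 6-methoxy-2-phenyl-2H-pyran-3(6H)-one F7. Nucleophilic epoxidation (H2O2, NaOH cat., MeOH, 0 °C) would give 2-methoxy-4-phenyl-3,7-dioxabicyclo[4.1.0]heptan-5-one F8. Aqueous acid (2 M H2SO4, 90 °C) would rearrange the epoxy ketone with loss of methanol and come back to the route at 6.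

**Further compounds**

F1 | step 5 | {5-[(4-methoxybenzyl)oxy]-4-oxo-6-phenyl-4H-pyran-2-yl}zinc chloride | COc1ccc(COc2c(-c3ccccc3)oc([Zn]Cl)cc2=O)cc1
F2 | step 5 | 6-iodo-3-[(4-methoxybenzyl)oxy]-2-phenyl-4H-pyran-4-one | COc1ccc(COc2c(-c3ccccc3)oc(I)cc2=O)cc1
F3 | step 5 | {5-[(4-methoxybenzyl)oxy]-4-oxo-6-phenyl-4H-pyran-2-yl}magnesium chloride | COc1ccc(COc2c(-c3ccccc3)oc([Mg]Cl)cc2=O)cc1
F4 | step 5 | chloromagnesium 1-{5-[(4-methoxybenzyl)oxy]-4-oxo-6-phenyl-4H-pyran-2-yl}-2-methoxy-4-oxocyclobut-2-en-1-olate (racemic) | Cl[Mg]OC1(C(OC)=CC1=O)c1cc(=O)c(OCc2ccc(OC)cc2)c(-c2ccccc2)o1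
F5 | step 6 | 6-(1-hydroxy-2-methoxy-4-oxocyclobut-2-en-1-yl)-3-[(4-methoxybenzyl)oxy]-2-phenyl-4H-pyran-4-one (racemic) | OC1(C(OC)=CC1=O)c1cc(=O)c(OCc2ccc(OC)cc2)c(-c2ccccc2)o1
F6 | step 6 | 5,8-dihydroxy-7-methoxy-3-[(4-methoxybenzyl)oxy]-2-phenyl-4H-chromen-4-one | COc1cc(O)c2c(=O)c(OCc3ccc(OC)cc3)c(-c3ccccc3)oc2c1O
F7 | step 2 | 6-methoxy-2-phenyl-2H-pyran-3(6H)-one (diastereomer mixture, racemic) | COC1C=CC(=O)C(c2ccccc2)O1
F8 | step 2 | 2-methoxy-4-phenyl-3,7-dioxabicyclo[4.1.0]heptan-5-one (diastereomer mixture, racemic) | COC1OC(c2ccccc2)C(=O)C2OC12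
A1 | direct plan | galangin (3,5,7-trihydroxy-2-phenyl-4H-chromen-4-one) | O=c1c(O)c(-c2ccccc2)oc2cc(O)cc(O)c12
A2 | direct plan | 3-(benzyloxy)-5-hydroxy-7-methoxy-2-phenyl-4H-chromen-4-one | COc1cc(O)c2c(=O)c(OCc3ccccc3)c(-c3ccccc3)oc2c1
A3 | direct plan | 3-(benzyloxy)-5-hydroxy-7-methoxy-4-oxo-2-phenyl-4H-chromen-8-yl butanoate | CCCC(=O)Oc1c(OC)cc(O)c2c(=O)c(OCc3ccccc3)c(-c3ccccc3)oc12
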